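# Proposed synthesis of gancaonin G by carbene-catalysed closure of ring C

Remark on the chemistry: the target is achiral. The one stereocentre formed on the way (C3 of 14 and 15) is carried as a racemate and disappears in step 9. Compounds 1, 2 and 9 are assumed to be purchased.

## Analysis of the target

Gancaonin G (18) is an isoflavone: benzo ring A is fused to the 4-pyranone ring C (O1, C2, C3, C4, C4a, C8a), and the 4-hydroxyphenyl ring B sits on C3. It has no stereocentre, so the only stereocentre of the route (C3 of ketol 14) is transient. Ring A is fully differentiated: 5-OH hydrogen-bonded to the C4 carbonyl, the 3-methylbut-2-enyl (prenyl) chain on C6, a methyl ether on C7 and hydrogen on C8. The sensitive groups are the two phenols and the prenyl alkene, which under protic or Lewis acid cyclises onto a neighbouring oxygen to a dimethylchroman and which tolerates neither hydrogenation nor electrophilic oxidants. The difficulty is therefore to place the prenyl group between two oxygens that must end up different, and to finish without strong acid, hydrogenolysis or oxidation. Two features are used. First, C3 and C4 are adjacent carbons that both trace back to carbonyl groups, C4 to an aldehyde on C4a and C3 to the aryl ketone of a phenacyl ether on the C8a oxygen, so ring C can close by forming C3–C4 once the aldehyde is reversed in polarity. Second, C6 with its oxygenated neighbours C5 and C7 is a locally symmetric 2-prenylresorcinol unit, so with both oxygens as methyl ethers the phenol 6 has two equivalent ortho positions, and the C5 ether is told apart only at the end through its chelation to the C4 carbonyl.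

## Retrosynthetic reasoning

**18 from 16.** The last operation only removes the methyl group on O5 and the methoxymethyl group on O4'. The two methyl ethers of 16 differ in reactivity: the C5 oxygen is peri to the C4 carbonyl and forms a six-membered chelate with a boron Lewis acid (seen as 17), while the C7 ether cannot. Keeping O5 as a methyl ether until here is what allows ring A to come from a symmetric precursor. The forward step has to cleave one O–CH3 bond and the acetal without protonating the prenyl alkene.

**16 from 14.** The C2=C3 double bond is taken back to a tertiary alcohol on C3 with C2 as a methylene. Water can only be lost toward C2, the sole neighbour carrying hydrogen, so there is no regiochemical question. The forward step activates the alcohol as sulfamate 15 and eliminates it under neutral conditions, so that the alpha-ketol neither rearranges nor ionises.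

**14 from 13 (key disconnection).** The C3–C4 bond is cut. This is the one bond of ring C that joins two former carbonyl carbons, and cutting it gives an open-chain keto aldehyde 13 in which the two ends are already tied through O1–C2. Cutting C4–C4a or C2–C3 would need acylation of an electron-rich arene or an enolate formylation, both of which bring acid or regiochemical problems. The forward reaction must make the aldehyde carbon nucleophilic under conditions mild enough for the prenyl group and the enolisable ketone.

**13 from 8 and 12.** The O1–C2 ether bond is cut to the salicylaldehyde 8 and the alpha-bromo ketone 12. This is the most reliable bond of the precursor to form, and it splits the molecule into a ring A piece and a ring B piece of similar size. The forward alkylation must stop at the ether and not continue to an aldol closure.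

**8 from 6.** The C4–C4a bond is cut, removing the formyl group. Phenol 6 is symmetric about the axis through C8a and C6, so ortho-formylation can give only one product, formed by way of the hydroxymethyl compound 7. The forward reaction must be ortho-selective and free of acid.

**6 from 5 from 4.** The C8a–O bond is cut. In 4 the future C8a is the only ring position without an ortho substituent, so a sterically governed C–H borylation to 5 followed by oxidation places the oxygen there and nowhere else. A classical electrophilic substitution would instead go ortho to a methoxy group.

**4 from 1 and 2.** The bond between C6 and the prenyl CH2 is cut. The position between the two methoxy groups of 1 is the most acidic, so metalation to 3 and alkylation with 2 fixes the prenyl group at C6 before any other substituent is present.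

**12 from 10 from 9.** The C–Br bond and the acetal are removed in turn. Protection comes first because a free phenol and a phenacyl bromide cannot coexist under base. The bromine is introduced through silyl enol ether 11 so that no acid meets the acetal.

## Alternatives that were turned down

**Alternative 1:** Ring A is dismantled completely and rebuilt on a preformed pyranone by a Danheiser benzannulation.
- Disconnection and key step: diazo ketone A2 undergoes a Wolff rearrangement, which moves the pyranonyl group onto the former diazo carbon (C8–C8a) and gives a vinylketene whose alkene is the C8a=C4a bond of the pyranone. Cycloaddition with the methoxy alkyne A3, opening of the cyclobutenone and a six-electron ring closure would form C5–C6, C7–C8 and C4a–C5 and give A1.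
- For: the polarity of A3 places 5-OH, the prenyl group and 7-OMe in one step with no regiochemical doubt. The 5-OH emerges free, so no chelated methyl ether has to be cleaved, and the endgame is only a fluoride desilylation. On the endgame this alternative is stronger than the chosen route, which needs a boron Lewis acid next to the prenyl group.
- Against: both partners need multi-step syntheses. A3 is a 1-alkoxyalkyne with a skipped alkene, volatile and easily hydrolysed or isomerised. The Wolff step needs light or heat on a photoactive, cross-conjugated pyranone. The final electrocyclisation must engage the pyranone C=C bond, and the ketene can also be trapped by prenyl alkenes. Four pericyclic events would have to work in sequence on a heteroaryl system that is not the usual substrate.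
- Comparison: the chosen strategy starts from a cheap arene and closes the ring by a catalytic reaction with direct precedent on the same substrate class. It pays with two functional-group steps after the key step.

**Alternative 2:** Ring C is made by aryne insertion, cutting O1–C8a and C4–C4a.
- Disconnection and key step: fluoride releases the aryne from silyl triflate A5. The enolate oxygen of hydroxyacrylate A6 adds at C8a, the aryne carbon remote from the 5-methoxy group, and the C4a aryl anion then acylates on the ester to give A4, which is the same compound as 16.
- For: this is the most convergent plan. It reaches 16 in one operation with no ketol and no dehydration, the methoxy group steers the aryne regiochemistry the right way, and the conditions are harmless to prenyl and acetal. On the number of steps after fragment union it is stronger than the chosen route.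
- Against: the enolate of A6 is ambident, and attack through carbon leads to insertion into a C–C bond instead of O-arylation. Ring closure requires the O-aryl and ester groups cis on the alkene, otherwise the aryl anion is simply protonated. The anion at C4a is flanked by two oxygen substituents and is hindered for the acylation. A5 would be made from phenol 6 by ortho-halogenation, silylation and triflation, so the overall step count is not lower.
- Comparison: the chosen strategy fixes which atoms bond by a tether, so no O/C selectivity or alkene geometry has to be relied on. It accepts one extra step to introduce the C2=C3 bond.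

**Alternative 3:** Ring A is cut at C8–C8a and C5–C6 in a [3+3] benzannulation.
- Disconnection and key step: the kinetic methyl enolate of sulcatone A8 displaces the methylthio group of pyranone ester A9 by addition–elimination (C8–C8a). The other alpha-carbon then acylates on the ester (C5–C6), and tautomerisation gives the 5,7-diol A7.
- For: the prenyl group arrives inside a commodity ketone and is placed at C6 unambiguously. The two phenols of A7 are told apart by classical selective methylation of the non-chelated 7-OH, and no aryl methyl ether has to be cleaved. On differentiation of O5 and O7 this alternative is at least as good as the chosen route.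
- Against: A9 has a second open electrophilic position, the future C2, where attack opens the pyranone ring. After the first bond is formed the most acidic site is the C8 methylene, so the ring closure needs a dianion that enolises at C6. A9 needs a bespoke synthesis, and methylation and deprotection still follow.
- Comparison: the chosen strategy keeps ring A aromatic throughout and risks only one catalytic ring closure, on a precursor that is six reliable steps from purchased materials.

Key step: step 8

## Route

Step 1
Reactants: 1 1,3-dimethoxybenzene; 2 1-bromo-3-methylbut-2-ene (prenyl bromide)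
Product: 4 1,3-dimethoxy-2-(3-methylbut-2-en-1-yl)benzene, via aryllithium 3 (not isolated)
Conditions: n-BuLi (1.1 equiv), THF, 0 °C → rt; then 2 (1.2 equiv), −78 °C → rt
Reagents that add atoms: n-butyllithium, [Li]CCCC (supplies only the lithium of 3; no atom of it remains in 4)
Why: Directed ortho-metalation: the C–H between the two methoxy groups is the most acidic and is coordinated from both sides, so 3 should form cleanly. SN2 alkylation then occurs at the primary carbon of the allylic bromide, because the SN2' mode would create a quaternary carbon.

Step 2
Reactants: 4 1,3-dimethoxy-2-(3-methylbut-2-en-1-yl)benzene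
Product: 5 2-[3,5-dimethoxy-4-(3-methylbut-2-en-1-yl)phenyl]-4,4,5,5-tetramethyl-1,3,2-dioxaborolane
Conditions: [Ir(OMe)(cod)]2 (1.5 mol %), 4,4'-di-tert-butyl-2,2'-bipyridine (3 mol %), B2pin2 (1.0 equiv), MTBE, 50 °C
Reagents that add atoms: bis(pinacolato)diboron, CC1(C)OB(OC1(C)C)B1OC(C)(C)C(C)(C)O1
Why: Iridium-catalysed aromatic C–H borylation is governed by sterics, and C5 is the only ring C–H of 4 without an ortho substituent, so boron should enter there. The hindered trisubstituted alkene is expected to be a much poorer substrate for the iridium tris(boryl) catalyst than this open aryl C–H bond.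

Step 3
Reactants: 5 2-[3,5-dimethoxy-4-(3-methylbut-2-en-1-yl)phenyl]-4,4,5,5-tetramethyl-1,3,2-dioxaborolane
Product: 6 3,5-dimethoxy-4-(3-methylbut-2-en-1-yl)phenol
Conditions: 30% aq H2O2 (3 equiv), 1 M aq NaOH, THF, 0 °C; then aq NH4Cl
Reagents that add atoms: hydrogen peroxide, OO (phenol oxygen)
Why: Oxidation of an arylboronate: hydroperoxide adds to boron and the aryl group migrates from boron to oxygen at the same ring carbon. Alkaline peroxide is nucleophilic and does not epoxidise an unactivated alkene, which is why electrophilic peroxy oxidants are avoided here.

Step 4
Reactants: 6 3,5-dimethoxy-4-(3-methylbut-2-en-1-yl)phenol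
Product: 8 6-hydroxy-2,4-dimethoxy-3-(3-methylbut-2-en-1-yl)benzaldehyde, via hydroxymethylphenol 7 (not isolated)
Conditions: MgCl2 (2 equiv), Et3N (4 equiv), paraformaldehyde (6 equiv), MeCN, 80 °C; then cold aq citric acid
Reagents that add atoms: paraformaldehyde (as formaldehyde), C=O
Why: Magnesium-mediated ortho-formylation of a phenol (Casnati–Skattebøl conditions): the magnesium phenoxide delivers formaldehyde to the ortho carbon through a chelate to give 7, which a second formaldehyde oxidises by hydride transfer. The two ortho positions of 6 are equivalent by symmetry, so only one aldehyde can form, and the basic medium spares the prenyl group.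

Step 5
Reactants: 9 1-(4-hydroxyphenyl)ethanone
Product: 10 1-[4-(methoxymethoxy)phenyl]ethanone
Conditions: MOMCl (1.3 equiv), i-Pr2NEt (2 equiv), CH2Cl2, 0 °C → rt
Reagents that add atoms: chloromethyl methyl ether, COCCl
Why: O-alkylation of a phenol with an alpha-chloro ether to give the acetal. The phenol is protected before bromine is introduced, because a phenoxide that already carries a phenacyl bromide would alkylate itself and exchange halide with the chloride set free.

Step 6
Reactants: 10 1-[4-(methoxymethoxy)phenyl]ethanone
Product: 12 2-bromo-1-[4-(methoxymethoxy)phenyl]ethanone, via silyl enol ether 11 (not isolated)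
Conditions: LiN(SiMe3)2 (1.1 equiv), THF, −78 °C; Me3SiCl (1.2 equiv), −78 → 0 °C; solvent change to pentane and filtration; then NBS (1.05 equiv), THF, −78 → 0 °C
Reagents that add atoms: N-bromosuccinimide, O=C1CCC(=O)N1Br (bromine of 12); chlorotrimethylsilane, C[Si](C)(C)Cl (silyl group of 11 only)
Why: Enolisation and O-silylation give 11, and electrophilic bromination of a silyl enol ether with NBS then places one bromine on the terminal carbon. No hydrogen bromide is released, so the acid-labile acetal should survive, and using the preformed enol ether limits the reaction to monobromination.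

Step 7
Reactants: 8 6-hydroxy-2,4-dimethoxy-3-(3-methylbut-2-en-1-yl)benzaldehyde; 12 2-bromo-1-[4-(methoxymethoxy)phenyl]ethanone
Product: 13 2,4-dimethoxy-6-{2-[4-(methoxymethoxy)phenyl]-2-oxoethoxy}-3-(3-methylbut-2-en-1-yl)benzaldehyde
Conditions: K2CO3 (1.5 equiv), acetone, rt
Reagents that add atoms: none
Why: Williamson ether synthesis: the potassium phenoxide of 8 displaces bromide from the highly SN2-reactive alpha-bromo ketone. A weak base at room temperature should keep the following intramolecular aldol (Rap–Stoermer benzofuran formation) from starting, and the electron-rich aldehyde carrying two ortho oxygen donors slows it further.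

Step 8
Reactants: 13 2,4-dimethoxy-6-{2-[4-(methoxymethoxy)phenyl]-2-oxoethoxy}-3-(3-methylbut-2-en-1-yl)benzaldehyde
Product: 14 racemic 3-hydroxy-5,7-dimethoxy-3-[4-(methoxymethoxy)phenyl]-6-(3-methylbut-2-en-1-yl)chroman-4-one
Conditions: 2-(pentafluorophenyl)-6,7-dihydro-5H-pyrrolo[2,1-c][1,2,4]triazol-2-ium tetrafluoroborate (20 mol %), Et3N (20 mol %), THF (0.05 M), 40 °C, Ar
Reagents that add atoms: none
Why: Et3N deprotonates the triazolium salt to the carbene, which adds to the aldehyde carbon (C4) of 13, and proton transfer gives the hydroxy-enamine (Breslow intermediate), an acyl anion equivalent at C4. This carbon attacks the tethered aryl ketone carbon (C3), forming the C3–C4 bond and closing ring C in a 6-exo-trig mode; proton transfer and loss of the carbene restore the C4 carbonyl and leave the tertiary alcohol on C3. The closest known reaction type is the carbene-catalysed intramolecular crossed aldehyde–ketone benzoin cyclisation of 2-(2-oxoalkoxy)benzaldehydes to 3-hydroxychroman-4-ones. The new stereocentre C3 is formed without control (achiral catalyst, racemate), which is acceptable because step 9 turns it into an sp2 carbon. The step needs the aldehyde to be the only acyl anion donor and the ketone the only acceptor: a ketone cannot form the hydroxy-enamine, the tether makes the six-ring closure intramolecular, and the two ortho oxygens hinder intermolecular homo-benzoin. The same ortho substituents and the electron-rich ring slow carbene addition, which is why a small, acidic N-pentafluorophenyl triazolium is used at raised loading. The base is weak and substoichiometric so that enolisation of the O–CH2–C=O unit and aldol closure do not compete, and air is excluded to keep the hydroxy-enamine from being oxidised.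

Step 9
Reactants: 14 racemic 3-hydroxy-5,7-dimethoxy-3-[4-(methoxymethoxy)phenyl]-6-(3-methylbut-2-en-1-yl)chroman-4-one
Product: 16 5,7-dimethoxy-3-[4-(methoxymethoxy)phenyl]-6-(3-methylbut-2-en-1-yl)-4H-chromen-4-one, via sulfamate ester 15 (not isolated)
Conditions: Burgess reagent (2.5 equiv), THF, rt → 65 °C
Reagents that add atoms: Burgess reagent (methyl N-(triethylammoniosulfonyl)carbamate), CC[N+](CC)(CC)S(=O)(=O)[N-]C(=O)OC (sulfamate group of 15 only; no atom of it remains in 16)
Why: Burgess dehydration: the tertiary alcohol is converted into sulfamate 15, which undergoes thermal syn-elimination (Ei). C2 is the only carbon with beta-hydrogens, so only the C2=C3 alkene can form, and the product gains the stabilisation of the 4-pyranone. The neutral conditions spare acetal and prenyl group, and the C3 stereocentre is removed.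

Step 10
Reactants: 16 5,7-dimethoxy-3-[4-(methoxymethoxy)phenyl]-6-(3-methylbut-2-en-1-yl)-4H-chromen-4-one
Product: 18 gancaonin G, 5-hydroxy-3-(4-hydroxyphenyl)-7-methoxy-6-(3-methylbut-2-en-1-yl)-4H-chromen-4-one, via bis(dichloroboryl) ether 17 (not isolated)
Conditions: BCl3 (1 M in CH2Cl2, 4 equiv), CH2Cl2, −78 → 0 °C; then cold aq NaHCO3
Reagents that add atoms: boron trichloride, ClB(Cl)Cl (boron and chlorine of 17 only; no atom of it remains in 18)
Why: Lewis-acid ether cleavage: BCl3 binds the C4 carbonyl and the peri 5-methoxy oxygen, and chloride removes the methyl group to leave a six-membered boron chelate. The acetal on O4' is cleaved faster still, while the unchelated 7-methyl ether is not attacked at this temperature. No protic acid is present until the buffered quench, which hydrolyses 17 to 18.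

## Compound list

1 | 1,3-dimethoxybenzene | COc1cccc(OC)c1 | starting material
2 | 1-bromo-3-methylbut-2-ene (prenyl bromide) | CC(C)=CCBr | starting material
3 | (2,6-dimethoxyphenyl)lithium | [Li]c1c(OC)cccc1OC | intermediate
4 | 1,3-dimethoxy-2-(3-methylbut-2-en-1-yl)benzene | COc1cccc(OC)c1CC=C(C)C | intermediate
5 | 2-[3,5-dimethoxy-4-(3-methylbut-2-en-1-yl)phenyl]-4,4,5,5-tetramethyl-1,3,2-dioxaborolane | COc1cc(B2OC(C)(C)C(C)(C)O2)cc(OC)c1CC=C(C)C | intermediate
6 | 3,5-dimethoxy-4-(3-methylbut-2-en-1-yl)phenol | COc1cc(O)cc(OC)c1CC=C(C)C | intermediate
7 | 2-(hydroxymethyl)-3,5-dimethoxy-4-(3-methylbut-2-en-1-yl)phenol | COc1cc(O)c(CO)c(OC)c1CC=C(C)C | intermediate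
8 | 6-hydroxy-2,4-dimethoxy-3-(3-methylbut-2-en-1-yl)benzaldehyde | COc1cc(O)c(C=O)c(OC)c1CC=C(C)C | intermediate
9 | 1-(4-hydroxyphenyl)ethanone | CC(=O)c1ccc(O)cc1 | starting material
10 | 1-[4-(methoxymethoxy)phenyl]ethanone | CC(=O)c1ccc(OCOC)cc1 | intermediate
11 | {1-[4-(methoxymethoxy)phenyl]ethenyl}oxy(trimethyl)silane | C=C(O[Si](C)(C)C)c1ccc(OCOC)cc1 | intermediate
12 | 2-bromo-1-[4-(methoxymethoxy)phenyl]ethanone | BrCC(=O)c1ccc(OCOC)cc1 | intermediate
13 | 2,4-dimethoxy-6-{2-[4-(methoxymethoxy)phenyl]-2-oxoethoxy}-3-(3-methylbut-2-en-1-yl)benzaldehyde | COCOc1ccc(cc1)C(=O)COc1cc(OC)c(CC=C(C)C)c(OC)c1C=O | intermediate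
14 | racemic 3-hydroxy-5,7-dimethoxy-3-[4-(methoxymethoxy)phenyl]-6-(3-methylbut-2-en-1-yl)chroman-4-one | COCOc1ccc(cc1)C1(O)COc2cc(OC)c(CC=C(C)C)c(OC)c2C1=O | intermediate
15 | racemic methyl N-[({5,7-dimethoxy-3-[4-(methoxymethoxy)phenyl]-6-(3-methylbut-2-en-1-yl)-4-oxochroman-3-yl}oxy)sulfonyl]carbamate (present as its triethylammonium salt) | COC(=O)NS(=O)(=O)OC1(COc2cc(OC)c(CC=C(C)C)c(OC)c2C1=O)c1ccc(OCOC)cc1 | intermediate
16 | 5,7-dimethoxy-3-[4-(methoxymethoxy)phenyl]-6-(3-methylbut-2-en-1-yl)-4H-chromen-4-one | COCOc1ccc(cc1)-c1coc2cc(OC)c(CC=C(C)C)c(OC)c2c1=O | intermediate
17 | 5-[(dichloroboranyl)oxy]-3-{4-[(dichloroboranyl)oxy]phenyl}-7-methoxy-6-(3-methylbut-2-en-1-yl)-4H-chromen-4-one | COc1cc2occ(-c3ccc(OB(Cl)Cl)cc3)c(=O)c2c(OB(Cl)Cl)c1CC=C(C)C | intermediate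
18 | gancaonin G, 5-hydroxy-3-(4-hydroxyphenyl)-7-methoxy-6-(3-methylbut-2-en-1-yl)-4H-chromen-4-one | COc1cc2occ(-c3ccc(O)cc3)c(=O)c2c(O)c1CC=C(C)C | target

## Step count and risk

Total step count: 10. Longest linear sequence: 8 steps (steps 1–4 and 7–10, from 1). Steps 5 and 6 form a two-step side branch that joins at step 7.

Least certain steps:

**Step 8 (key step).** Carbene addition and formation of the hydroxy-enamine may be slow, because the aldehyde is electron-rich and carries two ortho oxygen substituents. While the catalyst idles, base-induced enolisation of the ketone can lead to intramolecular aldol condensation, or the hydroxy-enamine can be oxidised by traces of air. The fallback gives up the umpolung closure and builds ring C by the deoxybenzoin route. It sets out from 8: addition of 4-(methoxymethoxy)benzylmagnesium chloride (2.5 equiv, THF, 0 °C; the first equivalent forms the magnesium phenoxide) should give the carbinol 2-{1-hydroxy-2-[4-(methoxymethoxy)phenyl]ethyl}-3,5-dimethoxy-4-(3-methylbut-2-en-1-yl)phenol F1. MnO2 in CH2Cl2 would oxidise the benzylic alcohol to the 2-hydroxydeoxybenzoin 1-[6-hydroxy-2,4-dimethoxy-3-(3-methylbut-2-en-1-yl)phenyl]-2-[4-(methoxymethoxy)phenyl]ethanone F2. Heating F2 with N,N-dimethylformamide dimethyl acetal in toluene at 80 °C supplies C2 as an enaminone that cyclises with loss of dimethylamine. The fallback comes back to the route at 16, bypassing 13, 14 and 15.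

**Step 10.** The prenyl alkene may be protonated or chlorinated by hydrogen chloride formed from traces of moisture. This would be followed by ring closure onto the O5 or O7 oxygen, or the chelated methyl ether may be cleaved incompletely if the temperature is kept low enough to protect the alkene. The fallback separates the two deprotections and uses no boron halide. It sets out from 16: MgI2·OEt2 in THF at 60 °C should remove only the chelated methyl group by iodide attack on the magnesium-bound ether, giving 5-hydroxy-7-methoxy-3-[4-(methoxymethoxy)phenyl]-6-(3-methylbut-2-en-1-yl)-4H-chromen-4-one F3. Brief treatment of F3 with dilute HCl in methanol at 40 °C would then remove the acetal. The fallback comes back at 18.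

**Step 2.** Hydroboration or vinylic borylation of the prenyl alkene by iridium hydride and boryl species may compete, the more so because borylation of the electron-rich ring is slow. The fallback reverses the order so that no alkene is present during catalysis. It sets out from 1:
- Borylation of 1 under the conditions of step 2 should give 2-(3,5-dimethoxyphenyl)-4,4,5,5-tetramethyl-1,3,2-dioxaborolane F4, and oxidation as in step 3 gives 3,5-dimethoxyphenol F5.
- Silylation (i-Pr3SiCl, imidazole, DMF) gives (3,5-dimethoxyphenoxy)tri(propan-2-yl)silane F6.
- n-BuLi in THF should metalate F6 between the two methoxy groups, since the bulky silyl ether is a poor director, and alkylation with 2 gives [3,5-dimethoxy-4-(3-methylbut-2-en-1-yl)phenoxy]tri(propan-2-yl)silane F7.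
- Bu4NF in THF removes the silyl group.

The fallback comes back at 6.

**Step 9.** The sulfamate may ionise to a benzylic cation next to the carbonyl and then undergo a 1,2-shift with ring contraction, or it may persist without elimination. The fallback replaces the one-pot syn-elimination by halide formation and base-induced dehydrohalogenation. It sets out from 14: SOCl2 and pyridine in CH2Cl2 at 0 °C should give racemic 3-chloro-5,7-dimethoxy-3-[4-(methoxymethoxy)phenyl]-6-(3-methylbut-2-en-1-yl)chroman-4-one F8. Li2CO3 and LiBr in DMF at 90 °C would then remove hydrogen chloride across C2–C3, as in the classical conversion of alpha-halo ketones into enones. The fallback comes back at 16.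

**Step 7.** Under carbonate the new ether can enolise and close onto the aldehyde, with dehydration to a 2-aroylbenzofuran (Rap–Stoermer reaction), before or after the alkylation is complete. The fallback forms the ether without base. It sets out from 12: HCO2Na in aqueous ethanol at reflux displaces bromide and the formate is hydrolysed in the same pot, giving 2-hydroxy-1-[4-(methoxymethoxy)phenyl]ethanone F9. A Mitsunobu reaction of F9 with 8 (PPh3, diisopropyl azodicarboxylate, THF, 0 °C → rt) would then give the ether. The fallback comes back at 13.

## Further compounds

F1 | step 8 | racemic 2-{1-hydroxy-2-[4-(methoxymethoxy)phenyl]ethyl}-3,5-dimethoxy-4-(3-methylbut-2-en-1-yl)phenol | COCOc1ccc(CC(O)c2c(O)cc(OC)c(CC=C(C)C)c2OC)cc1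
F2 | step 8 | 1-[6-hydroxy-2,4-dimethoxy-3-(3-methylbut-2-en-1-yl)phenyl]-2-[4-(methoxymethoxy)phenyl]ethanone | COCOc1ccc(CC(=O)c2c(O)cc(OC)c(CC=C(C)C)c2OC)cc1
F3 | step 10 | 5-hydroxy-7-methoxy-3-[4-(methoxymethoxy)phenyl]-6-(3-methylbut-2-en-1-yl)-4H-chromen-4-one | COCOc1ccc(cc1)-c1coc2cc(OC)c(CC=C(C)C)c(O)c2c1=O
F4 | step 2 | 2-(3,5-dimethoxyphenyl)-4,4,5,5-tetramethyl-1,3,2-dioxaborolane | COc1cc(OC)cc(c1)B1OC(C)(C)C(C)(C)O1
F5 | step 2 | 3,5-dimethoxyphenol | COc1cc(O)cc(OC)c1
F6 | step 2 | (3,5-dimethoxyphenoxy)tri(propan-2-yl)silane | COc1cc(OC)cc(O[Si](C(C)C)(C(C)C)C(C)C)c1
F7 | step 2 | [3,5-dimethoxy-4-(3-methylbut-2-en-1-yl)phenoxy]tri(propan-2-yl)silane | COc1cc(O[Si](C(C)C)(C(C)C)C(C)C)cc(OC)c1CC=C(C)C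
F8 | step 9 | racemic 3-chloro-5,7-dimethoxy-3-[4-(methoxymethoxy)phenyl]-6-(3-methylbut-2-en-1-yl)chroman-4-one | COCOc1ccc(cc1)C1(Cl)COc2cc(OC)c(CC=C(C)C)c(OC)c2C1=O
F9 | step 7 | 2-hydroxy-1-[4-(methoxymethoxy)phenyl]ethanone | OCC(=O)c1ccc(OCOC)cc1
A1 | alternative 1 | 4'-O-triisopropylsilyl gancaonin G, 5-hydroxy-7-methoxy-6-(3-methylbut-2-en-1-yl)-3-{4-[tri(propan-2-yl)silyloxy]phenyl}-4H-chromen-4-one | COc1cc2occ(-c3ccc(O[Si](C(C)C)(C(C)C)C(C)C)cc3)c(=O)c2c(O)c1CC=C(C)C
A2 | alternative 1 | 2-diazo-1-(4-oxo-5-{4-[tri(propan-2-yl)silyloxy]phenyl}-4H-pyran-2-yl)ethanone | [N-]=[N+]=CC(=O)c1cc(=O)c(co1)-c1ccc(O[Si](C(C)C)(C(C)C)C(C)C)cc1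
A3 | alternative 1 | 1-methoxy-5-methylhex-4-en-1-yne | COC#CCC=C(C)C
A4 | alternative 2 | 5,7-dimethoxy-3-[4-(methoxymethoxy)phenyl]-6-(3-methylbut-2-en-1-yl)-4H-chromen-4-one (identical with 16) | COCOc1ccc(cc1)-c1coc2cc(OC)c(CC=C(C)C)c(OC)c2c1=O
A5 | alternative 2 | 3,5-dimethoxy-4-(3-methylbut-2-en-1-yl)-2-(trimethylsilyl)phenyl trifluoromethanesulfonate | COc1cc(OS(=O)(=O)C(F)(F)F)c([Si](C)(C)C)c(OC)c1CC=C(C)C
A6 | alternative 2 | methyl 3-hydroxy-2-[4-(methoxymethoxy)phenyl]prop-2-enoate | COC(=O)C(=CO)c1ccc(OCOC)cc1
A7 | alternative 3 | 5,7-dihydroxy-3-[4-(methoxymethoxy)phenyl]-6-(3-methylbut-2-en-1-yl)-4H-chromen-4-one | COCOc1ccc(cc1)-c1coc2cc(O)c(CC=C(C)C)c(O)c2c1=O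
A8 | alternative 3 | 6-methylhept-5-en-2-one (sulcatone) | CC(=O)CCC=C(C)C
A9 | alternative 3 | methyl 5-[4-(methoxymethoxy)phenyl]-2-(methylsulfanyl)-4-oxo-4H-pyran-3-carboxylate | COC(=O)c1c(SC)occ(-c2ccc(OCOC)cc2)c1=O
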